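Drimane numbering is used (ring A: C1–C5 and C10; ring B: C5–C10; C11 benzylic). The route rests on one disconnection of ring A, at C1–C2 and at the ring-fusion bond C5–C10, to an acyclic (E)-dienyl ketone whose quaternary C9 carries a vinyl group (C10=C1). A thermal intramolecular Diels–Alder reaction closes rings A and B together and sets C10 from the C8/C9 pair, which comes from a bought lactone stereocentre and one substrate-controlled alkylation. The step exploits the C5=C6 alkene flanked by the C4 gem-dimethyl group: both are read as the trace of a C6 ketone conjugated to a C4-methyl diene.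

Key step: step 11

Assumption: compounds 1, 4 and 14 are taken as purchasable; aryl sulfates are drawn as neutral hydrogen sulfates although they would be handled as pyridinium or sodium salts.

Step 1
Reactants: 1 3,4-bis(benzyloxy)phenol
Product: 2 4,5-bis(benzyloxy)-2-hydroxybenzaldehyde
Conditions: MgCl2, Et3N, (CH2O)n, MeCN, reflux
Reagents that add atoms: paraformaldehyde (formaldehyde unit), C=O
Why: Magnesium phenoxide-directed ortho-formylation should place the formyl group at the unhindered ortho position, para to the C3 benzyloxy group.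

Step 2
Reactants: 2 4,5-bis(benzyloxy)-2-hydroxybenzaldehyde
Product: 3 4,5-bis(benzyloxy)-2-(methoxymethoxy)benzaldehyde
Conditions: MeOCH2Cl, i-Pr2NEt, DMAP (cat.), CH2Cl2, 0 → 25 °C
Reagents that add atoms: chloromethyl methyl ether, COCCl
Why: O-Alkylation of the phenol gives the MOM acetal, which later directs ortho-lithiation and can be removed by mild acid beside benzyl ethers.

Step 3
Reactants: 4 (4S)-4-methyloxolan-2-one; 3 4,5-bis(benzyloxy)-2-(methoxymethoxy)benzaldehyde
Product: 8 (3E,4S)-3-{[4,5-bis(benzyloxy)-2-(methoxymethoxy)phenyl]methylidene}-4-methyloxolan-2-one, via lithium enolate 5 (not isolated), via lithium aldolate 6 (not isolated), via aldol mesylate 7 (not isolated)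
Conditions: LiN(SiMe3)2, THF, −78 °C; 3, −78 °C; MsCl, −78 → 0 °C; Et3N, 0 → 25 °C
Reagents that add atoms: none
Why: Aldol condensation (aldol addition, mesylation, E1cB elimination) should give the conjugated arylidene lactone without touching the C8 stereocentre (lactone C4); the alkene geometry is of no consequence for step 4.

Step 4
Reactants: 8 (3E,4S)-3-{[4,5-bis(benzyloxy)-2-(methoxymethoxy)phenyl]methylidene}-4-methyloxolan-2-one
Product: 10 (3R,4S)-3-{[4,5-bis(benzyloxy)-2-(methoxymethoxy)phenyl]methyl}-3,4-dimethyloxolan-2-one, via lithium enolate 9 (not isolated)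
Conditions: LiBH(s-Bu)3, THF, −78 °C; MeI, HMPA, −78 → 0 °C
Reagents that add atoms: iodomethane, CI
Why: Conjugate reduction gives the lactone enolate regiospecifically, and its C-methylation (reductive alkylation) should occur anti to the neighbouring C4 methyl group, as in alkylations of β-substituted butyrolactone enolates, so that at the new quaternary carbon (C9) methyl is trans and arylmethyl cis to that methyl group.

Step 5
Reactants: 10 (3R,4S)-3-{[4,5-bis(benzyloxy)-2-(methoxymethoxy)phenyl]methyl}-3,4-dimethyloxolan-2-one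
Product: 11 (3R,4S)-3-{[4,5-bis(benzyloxy)-2-(methoxymethoxy)phenyl]methyl}-3,4-dimethyloxolan-2-ol (both anomers)
Conditions: i-Bu2AlH, CH2Cl2, −78 °C; aq. KNaC4H4O6
Reagents that add atoms: none
Why: Partial reduction of the lactone to the lactol by a dialkylaluminium hydride at low temperature, the aluminium acetal being stable until work-up.

Step 6
Reactants: 11 (3R,4S)-3-{[4,5-bis(benzyloxy)-2-(methoxymethoxy)phenyl]methyl}-3,4-dimethyloxolan-2-ol
Product: 12 (2S,3S)-3-{[4,5-bis(benzyloxy)-2-(methoxymethoxy)phenyl]methyl}-2,3-dimethylpent-4-en-1-ol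
Conditions: Ph3PCH3Br, KOt-Bu, THF, 0 → 65 °C
Reagents that add atoms: methyltriphenylphosphonium bromide, C[P+](c1ccccc1)(c1ccccc1)c1ccccc1.[Br-]
Why: Wittig methylenation of the open hydroxy-aldehyde form of the lactol gives the vinyl group on the quaternary carbon and frees the primary alcohol; the aldehyde has no α-hydrogen, so no stereocentre can be lost.

Step 7
Reactants: 12 (2S,3S)-3-{[4,5-bis(benzyloxy)-2-(methoxymethoxy)phenyl]methyl}-2,3-dimethylpent-4-en-1-ol
Product: 13 1,2-bis(benzyloxy)-4-[(2S,3S)-2-ethenyl-4-iodo-2,3-dimethylbutyl]-5-(methoxymethoxy)benzene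
Conditions: I2, PPh3, imidazole, CH2Cl2, 0 → 25 °C
Reagents that add atoms: iodine, II
Why: Appel-type iodination, in which iodide displaces the alkoxyphosphonium group at the primary carbon by SN2.

Step 8
Reactants: 14 ethyl (2E)-3-methyl-4-oxobut-2-enoate
Product: 15 ethyl (2E)-3-methylpenta-2,4-dienoate
Conditions: Ph3PCH3Br, KOt-Bu, THF, −78 → 0 °C
Reagents that add atoms: methyltriphenylphosphonium bromide, C[P+](c1ccccc1)(c1ccccc1)c1ccccc1.[Br-]
Why: Wittig methylenation of the aldehyde, which is far more electrophilic than the conjugated ester, should give the diene with the (2E) geometry of the starting material retained.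

Step 9
Reactants: 15 ethyl (2E)-3-methylpenta-2,4-dienoate
Product: 16 (2E)-N-methoxy-N,3-dimethylpenta-2,4-dienamide
Conditions: MeNH(OMe)·HCl, i-PrMgCl, THF, −20 → 0 °C
Reagents that add atoms: N,O-dimethylhydroxylamine hydrochloride, CNOC.Cl
Why: Aminolysis of the ester by the chloromagnesium amide (Weinreb amide formation) should leave both alkenes untouched.

Step 10
Reactants: 13 1,2-bis(benzyloxy)-4-[(2S,3S)-2-ethenyl-4-iodo-2,3-dimethylbutyl]-5-(methoxymethoxy)benzene; 16 (2E)-N-methoxy-N,3-dimethylpenta-2,4-dienamide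
Product: 18 (3E,7R,8S)-8-{[4,5-bis(benzyloxy)-2-(methoxymethoxy)phenyl]methyl}-3,7,8-trimethyldeca-1,3,9-trien-5-one, via alkyllithium 17 (not isolated)
Conditions: t-BuLi (2 equiv), Et2O/pentane, −78 °C; 16, −78 → 0 °C; H2O
Reagents that add atoms: none
Why: Iodine–lithium exchange followed by acylation of the primary alkyllithium (Weinreb ketone synthesis), in which the chelated tetrahedral intermediate prevents over-addition and releases the dienyl ketone on work-up.

Step 11
Reactants: 18 (3E,7R,8S)-8-{[4,5-bis(benzyloxy)-2-(methoxymethoxy)phenyl]methyl}-3,7,8-trimethyldeca-1,3,9-trien-5-one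
Product: 20 (3R,4R,4aS)-4-{[4,5-bis(benzyloxy)-2-(methoxymethoxy)phenyl]methyl}-3,4,8-trimethyl-3,4,4a,5,6,7-hexahydronaphthalen-1(2H)-one, via cycloadduct 19 (not isolated)
Conditions: PhMe (high dilution), BHT (cat.), 170 °C, sealed tube; then DBU (cat.), 25 °C
Reagents that add atoms: none
Why: Concerted, asynchronous thermal [4+2] cycloaddition (type 1 intramolecular Diels–Alder reaction of a deca-1,3,9-trien-5-one, the closest known class), in which the terminal vinyl carbon C1 bonds to the electrophilic δ-carbon C2 of the dienone and C10 bonds to C5; DBU then moves the C3=C4 alkene into conjugation through the dienolate. Ring A (C10, C1–C5) closes by the cycloaddition itself, and ring B (C5–C10) closes in the same event as the six-membered ring spanned by the four-atom tether C6–C9, helped by the gem-dialkyl effect of quaternary C9. C10 is the only lasting new stereocentre and is controlled by C9: the tether carbon C8 must take the outside position, the bulky arylmethyl group should then go anti to the forming C5–C10 bond and the small methyl group into the crowded inside position under the diene, which places H10 cis to the arylmethyl group as required; the axial C8 methyl group of this arrangement costs little because C6 is trigonal. The C5 stereocentre (endo or exo mode) is not controlled but is erased by the isomerisation, so both ring-fusion isomers converge on 20. The step therefore needs only π-facial selectivity at the vinyl group; regiochemistry is fixed by the tether, and the (E) geometry of C4=C5 lets the diene reach the s-cis form.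

Step 12
Reactants: 20 (3R,4R,4aS)-4-{[4,5-bis(benzyloxy)-2-(methoxymethoxy)phenyl]methyl}-3,4,8-trimethyl-3,4,4a,5,6,7-hexahydronaphthalen-1(2H)-one
Product: 22 (3R,4R,4aS)-4-{[4,5-bis(benzyloxy)-2-(methoxymethoxy)phenyl]methyl}-3,4,8,8-tetramethyl-2,3,4,4a,5,6,7,8-octahydronaphthalen-1-yl trifluoromethanesulfonate, via lithium enolate 21 (not isolated)
Conditions: Me2CuLi (from MeLi, CuI), Et2O, −20 → 0 °C; PhNTf2, THF/HMPA, 0 → 25 °C
Reagents that add atoms: lithium dimethylcuprate, [Li+].C[Cu-]C; N-phenylbis(trifluoromethanesulfonimide), O=S(=O)(N(c1ccccc1)S(=O)(=O)C(F)(F)F)C(F)(F)F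
Why: Conjugate addition of the Gilman cuprate to the s-cis alkylidene ketone (a pulegone-type enone) creates the C4 gem-dimethyl group without a new stereocentre, and O-triflation of the regiospecifically formed enolate fixes the double bond at C5=C6.

Step 13
Reactants: 22 (3R,4R,4aS)-4-{[4,5-bis(benzyloxy)-2-(methoxymethoxy)phenyl]methyl}-3,4,8,8-tetramethyl-2,3,4,4a,5,6,7,8-octahydronaphthalen-1-yl trifluoromethanesulfonate
Product: 23 1,2-bis(benzyloxy)-5-(methoxymethoxy)-4-{[(1R,2R,8aS)-1,2,5,5-tetramethyl-1,2,3,5,6,7,8,8a-octahydronaphthalen-1-yl]methyl}benzene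
Conditions: Pd(OAc)2 (cat.), PPh3, HCO2H, n-Bu3N, DMF, 60 °C
Reagents that add atoms: none
Why: Palladium-catalysed reduction of the enol triflate by formate (oxidative addition to zerovalent palladium, hydride transfer from formate with loss of CO2, reductive elimination) replaces the triflate by hydrogen with the alkene position retained.

Step 14
Reactants: 23 1,2-bis(benzyloxy)-5-(methoxymethoxy)-4-{[(1R,2R,8aS)-1,2,5,5-tetramethyl-1,2,3,5,6,7,8,8a-octahydronaphthalen-1-yl]methyl}benzene
Product: 25 2,3-bis(benzyloxy)-6-(methoxymethoxy)-5-{[(1R,2R,8aS)-1,2,5,5-tetramethyl-1,2,3,5,6,7,8,8a-octahydronaphthalen-1-yl]methyl}benzaldehyde, via aryllithium 24 (not isolated)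
Conditions: n-BuLi, TMEDA, THF, −78 → −20 °C; DMF, −78 → 0 °C; H2O
Reagents that add atoms: N,N-dimethylformamide, CN(C)C=O
Why: Directed ortho-metalation at the only ring position flanked by two oxygen substituents (between OMOM and OBn), followed by formylation of the aryllithium by DMF.

Step 15
Reactants: 25 2,3-bis(benzyloxy)-6-(methoxymethoxy)-5-{[(1R,2R,8aS)-1,2,5,5-tetramethyl-1,2,3,5,6,7,8,8a-octahydronaphthalen-1-yl]methyl}benzaldehyde
Product: 26 2,3-bis(benzyloxy)-6-hydroxy-5-{[(1R,2R,8aS)-1,2,5,5-tetramethyl-1,2,3,5,6,7,8,8a-octahydronaphthalen-1-yl]methyl}benzaldehyde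
Conditions: HCl (aq.), MeOH/THF, 40 °C
Reagents that add atoms: none
Why: Acid-catalysed acetal cleavage of the MOM ether, made easy by the ortho formyl group, should leave the benzyl ethers and the trisubstituted alkene untouched.

Step 16
Reactants: 26 2,3-bis(benzyloxy)-6-hydroxy-5-{[(1R,2R,8aS)-1,2,5,5-tetramethyl-1,2,3,5,6,7,8,8a-octahydronaphthalen-1-yl]methyl}benzaldehyde
Product: 27 3,4-bis(benzyloxy)-2-formyl-6-{[(1R,2R,8aS)-1,2,5,5-tetramethyl-1,2,3,5,6,7,8,8a-octahydronaphthalen-1-yl]methyl}phenyl hydrogen sulfate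
Conditions: SO3·pyridine, pyridine, 60 °C
Reagents that add atoms: sulfur trioxide–pyridine complex, [O-]S(=O)(=O)[n+]1ccccc1
Why: O-Sulfonation of the only free phenol by the sulfur trioxide complex gives the aryl sulfate monoester.

Step 17
Reactants: 27 3,4-bis(benzyloxy)-2-formyl-6-{[(1R,2R,8aS)-1,2,5,5-tetramethyl-1,2,3,5,6,7,8,8a-octahydronaphthalen-1-yl]methyl}phenyl hydrogen sulfate
Product: 28 2-formyl-3,4-dihydroxy-6-{[(1R,2R,8aS)-1,2,5,5-tetramethyl-1,2,3,5,6,7,8,8a-octahydronaphthalen-1-yl]methyl}phenyl hydrogen sulfate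
Conditions: H2 (1 atm), Pd/C, EtOAc/MeOH, 25 °C, stopped at full debenzylation
Reagents that add atoms: none
Why: Hydrogenolysis of the two aryl benzyl ethers over palladium on carbon should be much faster than hydrogenation of the hindered C5=C6 alkene or reduction of the hydrogen-bonded aryl aldehyde, and the aryl sulfate is inert.

Compound list
1 | 3,4-bis(benzyloxy)phenol | Oc1ccc(OCc2ccccc2)c(OCc2ccccc2)c1 | starting material
2 | 4,5-bis(benzyloxy)-2-hydroxybenzaldehyde | O=Cc1cc(OCc2ccccc2)c(OCc2ccccc2)cc1O | intermediate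
3 | 4,5-bis(benzyloxy)-2-(methoxymethoxy)benzaldehyde | O=Cc1cc(OCc2ccccc2)c(OCc2ccccc2)cc1OCOC | intermediate
4 | (4S)-4-methyloxolan-2-one ((S)-β-methyl-γ-butyrolactone) | C[C@@H]1COC(=O)C1 | starting material
5 | lithium enolate of 4 | C[C@@H]1COC([O-])=C1.[Li+] | intermediate
6 | lithium aldolate from 5 and 3 (4S; both new centres as mixtures) | C[C@@H]1COC(=O)C1C([O-])c1cc(OCc2ccccc2)c(OCc2ccccc2)cc1OCOC.[Li+] | intermediate
7 | methanesulfonate of the aldol adduct (4S; mixtures at the two other centres) | C[C@@H]1COC(=O)C1C(OS(C)(=O)=O)c1cc(OCc2ccccc2)c(OCc2ccccc2)cc1OCOC | intermediate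
8 | (3E,4S)-3-{[4,5-bis(benzyloxy)-2-(methoxymethoxy)phenyl]methylidene}-4-methyloxolan-2-one | C[C@@H]1COC(=O)/C1=C/c1cc(OCc2ccccc2)c(OCc2ccccc2)cc1OCOC | intermediate
9 | lithium enolate of (4S)-3-(arylmethyl)-4-methyloxolan-2-one | C[C@@H]1COC([O-])=C1Cc1cc(OCc2ccccc2)c(OCc2ccccc2)cc1OCOC.[Li+] | intermediate
10 | (3R,4S)-3-{[4,5-bis(benzyloxy)-2-(methoxymethoxy)phenyl]methyl}-3,4-dimethyloxolan-2-one | C[C@@H]1COC(=O)[C@]1(C)Cc1cc(OCc2ccccc2)c(OCc2ccccc2)cc1OCOC | intermediate
11 | (3R,4S)-3-{[4,5-bis(benzyloxy)-2-(methoxymethoxy)phenyl]methyl}-3,4-dimethyloxolan-2-ol (both anomers) | C[C@@H]1COC(O)[C@]1(C)Cc1cc(OCc2ccccc2)c(OCc2ccccc2)cc1OCOC | intermediate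
12 | (2S,3S)-3-{[4,5-bis(benzyloxy)-2-(methoxymethoxy)phenyl]methyl}-2,3-dimethylpent-4-en-1-ol | C[C@H](CO)[C@](C)(C=C)Cc1cc(OCc2ccccc2)c(OCc2ccccc2)cc1OCOC | intermediate
13 | 1,2-bis(benzyloxy)-4-[(2S,3S)-2-ethenyl-4-iodo-2,3-dimethylbutyl]-5-(methoxymethoxy)benzene | C[C@H](CI)[C@](C)(C=C)Cc1cc(OCc2ccccc2)c(OCc2ccccc2)cc1OCOC | intermediate
14 | ethyl (2E)-3-methyl-4-oxobut-2-enoate | CCOC(=O)/C=C(C)/C=O | starting material
15 | ethyl (2E)-3-methylpenta-2,4-dienoate | CCOC(=O)/C=C(C)/C=C | intermediate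
16 | (2E)-N-methoxy-N,3-dimethylpenta-2,4-dienamide | CON(C)C(=O)/C=C(C)/C=C | intermediate
17 | primary alkyllithium from 13 (Li in place of I, configuration unchanged) | C[C@H](C[Li])[C@](C)(C=C)Cc1cc(OCc2ccccc2)c(OCc2ccccc2)cc1OCOC | intermediate
18 | (3E,7R,8S)-8-{[4,5-bis(benzyloxy)-2-(methoxymethoxy)phenyl]methyl}-3,7,8-trimethyldeca-1,3,9-trien-5-one | C=C/C(C)=C/C(=O)C[C@@H](C)[C@](C)(C=C)Cc1cc(OCc2ccccc2)c(OCc2ccccc2)cc1OCOC | intermediate
19 | cycloadduct: 4-(arylmethyl)-3,4,8-trimethyl-3,4,4a,5,6,8a-hexahydronaphthalen-1(2H)-one, C8, C9, C10 as in 20, both epimers at C5 (position 8a) | C[C@@H]1CC(=O)C2C(C)=CCC[C@H]2[C@]1(C)Cc1cc(OCc3ccccc3)c(OCc3ccccc3)cc1OCOC | intermediate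
20 | (3R,4R,4aS)-4-{[4,5-bis(benzyloxy)-2-(methoxymethoxy)phenyl]methyl}-3,4,8-trimethyl-3,4,4a,5,6,7-hexahydronaphthalen-1(2H)-one | C[C@@H]1CC(=O)C2=C(C)CCC[C@H]2[C@]1(C)Cc1cc(OCc3ccccc3)c(OCc3ccccc3)cc1OCOC | intermediate
21 | lithium enolate (C5=C6–OLi) after conjugate methylation of 20 | C[C@@H]1CC([O-])=C2[C@@H](CCCC2(C)C)[C@]1(C)Cc1cc(OCc3ccccc3)c(OCc3ccccc3)cc1OCOC.[Li+] | intermediate
22 | (3R,4R,4aS)-4-{[4,5-bis(benzyloxy)-2-(methoxymethoxy)phenyl]methyl}-3,4,8,8-tetramethyl-2,3,4,4a,5,6,7,8-octahydronaphthalen-1-yl trifluoromethanesulfonate | C[C@@H]1CC(OS(=O)(=O)C(F)(F)F)=C2[C@@H](CCCC2(C)C)[C@]1(C)Cc1cc(OCc3ccccc3)c(OCc3ccccc3)cc1OCOC | intermediate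
23 | 1,2-bis(benzyloxy)-5-(methoxymethoxy)-4-{[(1R,2R,8aS)-1,2,5,5-tetramethyl-1,2,3,5,6,7,8,8a-octahydronaphthalen-1-yl]methyl}benzene | C[C@@H]1CC=C2[C@@H](CCCC2(C)C)[C@]1(C)Cc1cc(OCc3ccccc3)c(OCc3ccccc3)cc1OCOC | intermediate
24 | aryllithium from 23 (Li between the OMOM and OBn groups) | C[C@@H]1CC=C2[C@@H](CCCC2(C)C)[C@]1(C)Cc1cc(OCc3ccccc3)c(OCc3ccccc3)c([Li])c1OCOC | intermediate
25 | 2,3-bis(benzyloxy)-6-(methoxymethoxy)-5-{[(1R,2R,8aS)-1,2,5,5-tetramethyl-1,2,3,5,6,7,8,8a-octahydronaphthalen-1-yl]methyl}benzaldehyde | C[C@@H]1CC=C2[C@@H](CCCC2(C)C)[C@]1(C)Cc1cc(OCc3ccccc3)c(OCc3ccccc3)c(C=O)c1OCOC | intermediate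
26 | 2,3-bis(benzyloxy)-6-hydroxy-5-{[(1R,2R,8aS)-1,2,5,5-tetramethyl-1,2,3,5,6,7,8,8a-octahydronaphthalen-1-yl]methyl}benzaldehyde | C[C@@H]1CC=C2[C@@H](CCCC2(C)C)[C@]1(C)Cc1cc(OCc3ccccc3)c(OCc3ccccc3)c(C=O)c1O | intermediate
27 | 3,4-bis(benzyloxy)-2-formyl-6-{[(1R,2R,8aS)-1,2,5,5-tetramethyl-1,2,3,5,6,7,8,8a-octahydronaphthalen-1-yl]methyl}phenyl hydrogen sulfate | C[C@@H]1CC=C2[C@@H](CCCC2(C)C)[C@]1(C)Cc1cc(OCc3ccccc3)c(OCc3ccccc3)c(C=O)c1OS(=O)(=O)O | intermediate
28 | 2-formyl-3,4-dihydroxy-6-{[(1R,2R,8aS)-1,2,5,5-tetramethyl-1,2,3,5,6,7,8,8a-octahydronaphthalen-1-yl]methyl}phenyl hydrogen sulfate | C[C@@H]1CC=C2[C@@H](CCCC2(C)C)[C@]1(C)Cc1cc(O)c(O)c(C=O)c1OS(=O)(=O)O | target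

Total step count: 17. Longest linear sequence: 15 steps (steps 1–7 and 10–17, from 1).

Steps most likely to fail

Step 11 may fail through poor π-facial discrimination at the vinyl group (methyl against arylmethyl on C9) or through a cycloaddition too slow to compete with thermal isomerisation of the dienone. The fallback sets out from lactol 11 and returns at alkene 23. It replaces the vinyl group by a (Z)-2-(phenylsulfanyl)vinyl group, whose cis sulfur substituent should force the C9 methyl group into the alkene plane by 1,3-allylic strain, so that the diene delivered through C8 can only add anti to the arylmethyl group. Lactol 11 is homologated (Ohira–Bestmann reaction: dimethyl (1-diazo-2-oxopropyl)phosphonate, K2CO3, MeOH) to the alkynol F1. Base-mediated anti-Markovnikov addition of thiophenol (PhSH, Cs2CO3, DMSO) should give the (Z)-vinyl sulfide alcohol F2, and iodination as in step 7 the iodide F3. Iodine–lithium exchange to the alkyllithium F4 (not isolated) and acylation by 16 as in step 10 give the trienone F5. Heating as in step 11 gives the cycloadduct F6 (not isolated) and, after DBU, the enone F7. Cuprate addition and triflation as in step 12 lead through the lithium enolate F8 (not isolated) to the enol triflate F9, and reduction as in step 13 to the sulfide F10. Reductive desulfurisation (NiCl2·6H2O, NaBH4, MeOH/THF, 0 °C) then gives 23.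

Step 12 may fail through sluggish conjugate addition to the tetrasubstituted enone or incomplete O-triflation of the hindered copper-containing enolate. The fallback sets out from enone 20 and returns at enol triflate 22. It separates the two events: chlorosilane-accelerated, copper-catalysed Grignard addition (MeMgBr, CuBr·SMe2 cat., Me3SiCl, HMPA, THF, −78 °C) gives the isolable trimethylsilyl enol ether F11. MeLi (THF, 0 °C) then regenerates the copper-free lithium enolate 21, which is triflated by N-(5-chloropyridin-2-yl)bis(trifluoromethanesulfonimide) to give 22.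

Step 17 may fail through over-reduction, that is hydrogenation of the C5=C6 alkene or of the formyl group during hydrogenolysis. The fallback sets out from aldehyde 25 and returns at target 28, and avoids hydrogen altogether. BCl3 with pentamethylbenzene (CH2Cl2, −78 °C) removes both benzyl ethers and the MOM ether to give the triol F12. 1,1'-Carbonyldiimidazole (one equivalent, THF, 0 °C) should close the catechol pair to the cyclic carbonate F13, leaving the third phenol free. SO3·pyridine then gives the sulfate F14, and mild hydrolysis of the carbonate (NaHCO3, MeOH/H2O) gives 28.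

Further compounds
F1 | step 11 | (2S,3R)-3-{[4,5-bis(benzyloxy)-2-(methoxymethoxy)phenyl]methyl}-2,3-dimethylpent-4-yn-1-ol | C[C@H](CO)[C@](C)(C#C)Cc1cc(OCc2ccccc2)c(OCc2ccccc2)cc1OCOC
F2 | step 11 | (2S,3R,4Z)-3-{[4,5-bis(benzyloxy)-2-(methoxymethoxy)phenyl]methyl}-2,3-dimethyl-5-(phenylsulfanyl)pent-4-en-1-ol | C[C@H](CO)[C@](C)(/C=C\Sc2ccccc2)Cc1cc(OCc2ccccc2)c(OCc2ccccc2)cc1OCOC
F3 | step 11 | primary iodide of F2 (I in place of OH, configuration unchanged) | C[C@H](CI)[C@](C)(/C=C\Sc2ccccc2)Cc1cc(OCc2ccccc2)c(OCc2ccccc2)cc1OCOC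
F4 | step 11 | alkyllithium from F3 (Li in place of I) | C[C@H](C[Li])[C@](C)(/C=C\Sc2ccccc2)Cc1cc(OCc2ccccc2)c(OCc2ccccc2)cc1OCOC
F5 | step 11 | (3E,9Z)-8-{[4,5-bis(benzyloxy)-2-(methoxymethoxy)phenyl]methyl}-3,7,8-trimethyl-10-(phenylsulfanyl)deca-1,3,9-trien-5-one (C7 and C8 as in 18) | C=C/C(C)=C/C(=O)C[C@@H](C)[C@](C)(/C=C\Sc2ccccc2)Cc1cc(OCc2ccccc2)c(OCc2ccccc2)cc1OCOC
F6 | step 11 | cycloadduct of F5: 19 bearing a phenylsulfanyl group on C1 cis to C9, both epimers at C5 | C[C@@H]1CC(=O)C2C(C)=CC[C@@H](Sc3ccccc3)[C@H]2[C@]1(C)Cc1cc(OCc3ccccc3)c(OCc3ccccc3)cc1OCOC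
F7 | step 11 | enone 20 bearing a phenylsulfanyl group on C1 (position 5 of the naphthalenone) cis to C9 | C[C@@H]1CC(=O)C2=C(C)CC[C@@H](Sc3ccccc3)[C@H]2[C@]1(C)Cc1cc(OCc3ccccc3)c(OCc3ccccc3)cc1OCOC
F8 | step 11 | lithium enolate from F7 after conjugate methylation | C[C@@H]1CC([O-])=C2[C@@H]([C@H](Sc3ccccc3)CCC2(C)C)[C@]1(C)Cc1cc(OCc3ccccc3)c(OCc3ccccc3)cc1OCOC.[Li+]
F9 | step 11 | enol triflate 22 bearing the C1 phenylsulfanyl group | C[C@@H]1CC(OS(=O)(=O)C(F)(F)F)=C2[C@@H]([C@H](Sc3ccccc3)CCC2(C)C)[C@]1(C)Cc1cc(OCc3ccccc3)c(OCc3ccccc3)cc1OCOC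
F10 | step 11 | alkene 23 bearing the C1 phenylsulfanyl group | C[C@@H]1CC=C2[C@@H]([C@H](Sc3ccccc3)CCC2(C)C)[C@]1(C)Cc1cc(OCc3ccccc3)c(OCc3ccccc3)cc1OCOC
F11 | step 12 | trimethylsilyl enol ether corresponding to enolate 21 (OSiMe3 on C6, C5=C6) | C[C@@H]1CC(O[Si](C)(C)C)=C2[C@@H](CCCC2(C)C)[C@]1(C)Cc1cc(OCc3ccccc3)c(OCc3ccccc3)cc1OCOC
F12 | step 17 | 2,3,6-trihydroxy-5-{[(1R,2R,8aS)-1,2,5,5-tetramethyl-1,2,3,5,6,7,8,8a-octahydronaphthalen-1-yl]methyl}benzaldehyde | C[C@@H]1CC=C2[C@@H](CCCC2(C)C)[C@]1(C)Cc1cc(O)c(O)c(C=O)c1O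
F13 | step 17 | cyclic carbonate of the catechol pair of F12 (third phenol free) | C[C@@H]1CC=C2[C@@H](CCCC2(C)C)[C@]1(C)Cc1cc3OC(=O)Oc3c(C=O)c1O
F14 | step 17 | hydrogen sulfate of F13 at the free phenol | C[C@@H]1CC=C2[C@@H](CCCC2(C)C)[C@]1(C)Cc1cc3OC(=O)Oc3c(C=O)c1OS(=O)(=O)O
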